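**Plan**

1. Retrosynthetic cuts: the two ester C–O bonds of the side chain, with both Z-alkenes traced back to alkynes; in ring B the C9–O bond and the C7=C11 bond, back to a trans-decalone; in ring A the carbon C4 with its methyl is taken out from between C3 and C5, which turns ring A into a cyclopentanone.
2. Enabling feature: in ring A the oxygen-bearing C3 is separated from the quaternary, methyl-bearing ring-fusion carbon C5 only by C4H(CH3), and ring B carries C8=O. Without C4 the skeleton is the cyclopentanone/cyclohexenone pair of the (S)-Hajos–Parrish ketone, with C5 as its angular carbon.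
3. Forward order: ring B and C5 come with the starting ketone. Ring A arises by a one-carbon ring expansion in which C5 shifts from C3 to a carbenoid carbon that becomes C4, ending in the C3–C4 enolate. Then follow one Li/NH3 reduction, acetone aldol condensation at C7, hydroxylation at C9, attachment of the chain as a diyne acid and a twofold Lindlar reduction.
4. Stereochemistry: C5 from the proline-derived ketone; C4 by axial protonation of the ring-expanded enolate anti to the C5 methyl; C10 (trans junction) and C3 (equatorial OH) in the dissolving-metal step; C9 by enolate oxidation anti to the axial C5 methyl; the side-chain carbinol from (S)-pent-1-yn-3-ol; both Z-alkenes by syn-hydrogenation.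

Key step: step 2

Remark on numbering: eremophilane numbering is used for all bicyclic compounds, the hydrindanes included. C3 is the oxygenated carbon of ring A, C4 is CH(CH3), C5 is the quaternary C–CH3, C8 is the ring-B carbonyl carbon, C9 its α-carbon next to the ring junction, C10 the ring-fusion CH. β is the face of the C5 methyl, α the opposite face.
Remark on supply: (S)-pent-1-yn-3-ol is taken as a purchasable enantiopure building block.

**Route**

Step 1
Reactants: 1 (S)-Hajos–Parrish ketone, (7aS)-7a-methyl-2,3,7,7a-tetrahydro-1H-indene-1,5(6H)-dione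
Product: 2 enone dithiolane of 1 (C8 carbonyl as 1,3-dithiolane, C9=C10 unmoved, cyclopentanone free)
Conditions: HS(CH2)2SH (1.05 equiv), BF3·OEt2 (cat.), MeOH, 0 °C → rt
Reagents that add atoms: ethane-1,2-dithiol, SCCS
Why: Acid-catalysed thioketalisation should be faster at the conjugated carbonyl than at the neopentyl cyclopentanone carbonyl (the selectivity known for Δ4-3,17-diketo steroids), and enone thioketals keep the C=C in place; no stereocenter is touched.

Step 2
Reactants: 2 enone dithiolane of 1; 3 1,1-dibromoethane
Product: 7 ring-expanded ketone 4β,5β-dimethyl-3-oxo-octal-9(10)-ene 8-ethylene dithioketal, via lithium dibromoethyl alkoxide 4 (not isolated), via β-oxido carbenoid 5 (not isolated), via ring-expanded lithium enolate 6 (not isolated)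
Conditions: 3 (1.3 equiv), THF/Et2O, −95 °C, LDA (1.3 equiv) added slowly; n-BuLi (1.5 equiv), −95 → −20 °C; then −78 °C, AcOH/THF
Reagents that add atoms: none
Why: 1,1-Dibromoethyllithium, made and trapped in situ, adds to the only free carbonyl from the face anti to the angular methyl, and Br/Li exchange gives the β-oxido carbenoid 5, in which the ring bond C3–C5 anti to the C–Br bond shifts to the carbenoid carbon as LiBr leaves, giving the C3–C4 enolate 6 regiospecifically (closest known reaction type: the Nozaki–Yamamoto β-oxido carbenoid homologation of cycloalkanones with 1,1-dibromoalkyllithiums). Ring A is therefore not closed by a cyclisation but enlarged from five to six members by a [1,2]-shift of carbon, which inserts C4 with its methyl between C3 and C5. C5 migrates with retention, so the quaternary centre of 1 is carried over, while the configuration of the carbenoid carbon is erased in the planar enolate, which makes the step convergent for both diastereomers of 5. C4 is then set by protonation of 6 at −78 °C: the proton should enter axially on the α face, anti to the axial C5 methyl on the neighbouring carbon, leaving the C4 methyl equatorial and cis to the C5 methyl. The step needs migration of the quaternary C5 and not of the methylene C2, and the more substituted, more electron-rich carbon is expected to be the better migrating group toward the electron-poor carbenoid carbon. Chemoselectivity for the cyclopentanone is secured by the dithiolane on C8.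

Step 3
Reactants: 7 ring-expanded ketone 4β,5β-dimethyl-3-oxo-octal-9(10)-ene 8-ethylene dithioketal
Product: 8 ene-dione (4aR,5R)-4a,5-dimethyl-4,4a,7,8-tetrahydronaphthalene-2,6(3H,5H)-dione
Conditions: MeI (excess), CaCO3, MeCN/H2O 4:1, 45 °C
Reagents that add atoms: water, O
Why: S-Methylation and hydrolysis (dethioketalisation of an allylic dithiolane) under buffered, non-enolising conditions should free the enone without touching the C4 centre next to the C3 ketone.

Step 4
Reactants: 8 ene-dione
Product: 10 3α-hydroxy-4β,5β-dimethyl-trans-decal-8-one (10α-H), via dilithium enolate alkoxide 9 (not isolated)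
Conditions: Li (6 equiv), NH3(l)/THF, t-BuOH (2.2 equiv), −78 °C; isoprene; solid NH4Cl
Reagents that add atoms: none
Why: Dissolving-metal (Birch-type) reduction: the enone is reduced first, axial protonation of the C10 carbanion gives the trans ring junction (10α-H) and a C8 enolate that is safe from further reduction, and the C3 ketone is reduced through its ketyl to the thermodynamically favoured equatorial 3α-alkoxide (the axial epimer would be 1,3-diaxial to the C5 methyl).

Step 5
Reactants: 10 3α-hydroxy-4β,5β-dimethyl-trans-decal-8-one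
Product: 11 3α-triethylsilyloxy-4β,5β-dimethyl-trans-decal-8-one
Conditions: TESCl, imidazole, DMF, 0 °C → rt
Reagents that add atoms: chlorotriethylsilane, CC[Si](Cl)(CC)CC
Why: Standard silylation of the only hydroxyl; the TES ether is chosen because it can later be removed in the presence of a TBS ether.

Step 6
Reactants: 11 3α-triethylsilyloxy-4β,5β-dimethyl-trans-decal-8-one; 12 acetone
Product: 14 7α-(2-hydroxypropan-2-yl) aldol of 11, via lithium Δ7 enolate 13 (not isolated)
Conditions: LDA (1.1 equiv), THF, −78 °C; acetone (3 equiv), −78 °C; AcOH quench at −78 °C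
Reagents that add atoms: none
Why: Kinetic deprotonation of a trans-fused decalone of this type goes to the methylene remote from the ring junction (C7, as in the Δ2 enolates of 5α-3-keto steroids), and the directed aldol addition to acetone should place the new group equatorial (7α); this centre is removed in step 7.

Step 7
Reactants: 14 7α-(2-hydroxypropan-2-yl) aldol of 11
Product: 16 3α-triethylsilyloxy-eremophil-7(11)-en-8-one (10α-H), via tertiary mesylate 15 (not isolated)
Conditions: MsCl, Et3N, CH2Cl2, 0 °C → rt; then DBU, rt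
Reagents that add atoms: none
Why: Mesylation of the tertiary aldol hydroxyl (through sulfene) followed by E1cB elimination through the C7 enolate should give the conjugated, tetrasubstituted isopropylidene ketone and not the isopropenyl isomer.

Step 8
Reactants: 16 3α-triethylsilyloxy-eremophil-7(11)-en-8-one
Product: 18 9α-hydroxy-3α-triethylsilyloxy-eremophil-7(11)-en-8-one, via potassium C8–C9 enolate 17 (not isolated)
Conditions: KHMDS (1.2 equiv), THF, −78 °C; Davis oxaziridine (1.5 equiv), −78 °C; AcOH
Reagents that add atoms: 3-phenyl-2-(phenylsulfonyl)oxaziridine, O=S(=O)(c1ccccc1)N1OC1c1ccccc1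
Why: C7 has no hydrogen left, so kinetic deprotonation should take the α′ proton at C9 (cross-conjugated enolate, preferred over γ-deprotonation at −78 °C), and the Davis enolate oxidation should deliver oxygen to the α face, away from the C5 methyl that is 1,3-diaxial to the β face of C9, giving the equatorial 9α-OH, which is also the more stable ketol epimer.

Step 9
Reactants: 18 9α-hydroxy-3α-triethylsilyloxy-eremophil-7(11)-en-8-one
Product: 19 9α-(tert-butyldimethylsilyloxy)-3α-triethylsilyloxy-eremophil-7(11)-en-8-one
Conditions: TBSOTf, 2,6-lutidine, CH2Cl2, −40 → 0 °C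
Reagents that add atoms: tert-butyldimethylsilyl triflate, CC(C)(C)[Si](C)(C)OS(=O)(=O)C(F)(F)F
Why: Silyl triflate silylation of the hindered ketol hydroxyl under weakly basic conditions; this blocks O9 so that only O3 can be acylated later.

Step 10
Reactants: 19 9α-(tert-butyldimethylsilyloxy)-3α-triethylsilyloxy-eremophil-7(11)-en-8-one
Product: 20 9α-(tert-butyldimethylsilyloxy)-3α-hydroxy-eremophil-7(11)-en-8-one
Conditions: PPTS (0.2 equiv), MeOH/CH2Cl2, 0 °C → rt
Reagents that add atoms: none
Why: Acid-catalysed methanolysis cleaves a secondary TES ether far faster than a secondary TBS ether, so only the 3α-hydroxyl should be set free.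

Step 11
Reactants: 21 (S)-pent-1-yn-3-ol
Product: 26 tert-butyl (S)-4-hydroxyhex-2-ynoate, via lithium alkoxide 22 (not isolated), via O-trimethylsilyl ether 23 (not isolated), via lithium acetylide 24 (not isolated), via silylated tert-butyl ynoate 25 (not isolated)
Conditions: n-BuLi (1.0 equiv), THF, −78 °C; TMSCl (1.0 equiv), → 0 °C; n-BuLi (1.05 equiv), −78 °C; Boc2O, −78 → −20 °C; citric acid, MeOH, rt
Reagents that add atoms: di-tert-butyl dicarbonate, CC(C)(C)OC(=O)OC(=O)OC(C)(C)C
Why: Transient O-silylation leaves the acetylide as the only nucleophile, which is C-acylated by Boc2O to the tert-butyl ynoate (acylation of a lithium acetylide); the carbinol centre is not involved and keeps its S configuration.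

Step 12
Reactants: 26 tert-butyl (S)-4-hydroxyhex-2-ynoate; 27 hex-2-ynoic acid
Product: 28 tert-butyl (S)-4-(hex-2-ynoyloxy)hex-2-ynoate
Conditions: DCC, DMAP (5 mol %), CH2Cl2, 0 °C
Reagents that add atoms: none
Why: Steglich esterification of the secondary propargylic alcohol with retention at the carbinol carbon; the tert-butyl ester keeps the future acid masked.

Step 13
Reactants: 28 tert-butyl (S)-4-(hex-2-ynoyloxy)hex-2-ynoate
Product: 29 (S)-4-(hex-2-ynoyloxy)hex-2-ynoic acid
Conditions: TFA/CH2Cl2 1:4, 0 °C → rt
Reagents that add atoms: none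
Why: Acidolysis of the tert-butyl ester (loss of isobutene) should leave the secondary propargylic ester, which cannot ionise readily, untouched.

Step 14
Reactants: 20 9α-(tert-butyldimethylsilyloxy)-3α-hydroxy-eremophil-7(11)-en-8-one; 29 (S)-4-(hex-2-ynoyloxy)hex-2-ynoic acid
Product: 30 3-O-[(S)-4-(hex-2-ynoyloxy)hex-2-ynoyl] ester of 20
Conditions: DCC, DMAP (0.1 equiv), CH2Cl2, −10 → 0 °C
Reagents that add atoms: none
Why: Steglich esterification of the only free hydroxyl (equatorial 3α-OH, O9 silylated) with retention at C3; the chain is brought in at the alkyne level so that no Z-enoate is exposed to the acylation catalyst.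

Step 15
Reactants: 30 3-O-[(S)-4-(hex-2-ynoyloxy)hex-2-ynoyl] ester of 20
Product: 31 9-O-TBS ether of the target
Conditions: H2 (1 atm), Lindlar catalyst (Pd/CaCO3/Pb), quinoline, EtOAc, rt
Reagents that add atoms: none
Why: Lindlar syn-semihydrogenation of both ynoates should give both (Z)-enoates at once, the tetrasubstituted enone C=C being inert and the γ-oxygen being acylated so that no butenolide can form.

Step 16
Reactants: 31 9-O-TBS ether of the target
Product: 32 target CNP0170141.1, (1R,2R,4aR,5S,8aR)-5-hydroxy-1,8a-dimethyl-6-oxo-7-(propan-2-ylidene)decahydronaphthalen-2-yl (S,2Z)-4-[(2Z)-hex-2-enoyloxy]hex-2-enoate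
Conditions: HF·pyridine, pyridine/THF, 0 °C → rt
Reagents that add atoms: none
Why: Buffered fluoride desilylation removes the TBS ether from O9 under conditions that should leave the esters, the Z-alkenes and the epimerisable ketol untouched.

**Compound list**

1 | (S)-Hajos–Parrish ketone, (7aS)-7a-methyl-2,3,7,7a-tetrahydro-1H-indene-1,5(6H)-dione | C[C@]12CCC(=O)C=C1CCC2=O | starting material
2 | enone dithiolane of 1 | C[C@]12CCC3(SCCS3)C=C1CCC2=O | intermediate
3 | 1,1-dibromoethane | CC(Br)Br | starting material
4 | lithium alkoxide of the 1,1-dibromoethyl carbinol (O cis to the angular methyl) | C[C@]12CCC3(SCCS3)C=C1CC[C@@]2(O[Li])C(C)(Br)Br | intermediate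
5 | β-oxido carbenoid (1-bromo-1-lithioethyl lithium alkoxide, both configurations at the carbenoid carbon) | C[C@]12CCC3(SCCS3)C=C1CC[C@@]2(O[Li])C(C)(Br)[Li] | intermediate
6 | ring-expanded lithium C3–C4 enolate | [Li]OC1=C(C)[C@@]2(C)CCC3(SCCS3)C=C2CC1 | intermediate
7 | ring-expanded ketone, 4β,5β-dimethyl-3-oxo-octal-9(10)-ene 8-ethylene dithioketal | O=C1CCC2=CC3(SCCS3)CC[C@]2(C)[C@H]1C | intermediate
8 | ene-dione, (4aR,5R)-4a,5-dimethyl-4,4a,7,8-tetrahydronaphthalene-2,6(3H,5H)-dione | O=C1CCC2=CC(=O)CC[C@]2(C)[C@H]1C | intermediate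
9 | dilithium 3α-alkoxide C8–C9 enolate (trans junction) | [Li]O[C@@H]1CC[C@H]2C=C(O[Li])CC[C@]2(C)[C@H]1C | intermediate
10 | 3α-hydroxy-4β,5β-dimethyl-trans-decal-8-one (10α-H) | O[C@@H]1CC[C@H]2CC(=O)CC[C@]2(C)[C@H]1C | intermediate
11 | 3α-triethylsilyloxy-4β,5β-dimethyl-trans-decal-8-one | CC[Si](CC)(CC)O[C@@H]1CC[C@H]2CC(=O)CC[C@]2(C)[C@H]1C | intermediate
12 | acetone | CC(C)=O | starting material
13 | lithium Δ7 (C7–C8) enolate of 11 | CC[Si](CC)(CC)O[C@@H]1CC[C@H]2CC(O[Li])=CC[C@]2(C)[C@H]1C | intermediate
14 | 7α-(2-hydroxypropan-2-yl) aldol of 11 | CC[Si](CC)(CC)O[C@@H]1CC[C@H]2CC(=O)[C@H](C(C)(C)O)C[C@]2(C)[C@H]1C | intermediate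
15 | tertiary mesylate of 14 | CC[Si](CC)(CC)O[C@@H]1CC[C@H]2CC(=O)[C@H](C(C)(C)OS(C)(=O)=O)C[C@]2(C)[C@H]1C | intermediate
16 | 3α-triethylsilyloxy-eremophil-7(11)-en-8-one (10α-H) | CC[Si](CC)(CC)O[C@@H]1CC[C@H]2CC(=O)C(=C(C)C)C[C@]2(C)[C@H]1C | intermediate
17 | potassium C8–C9 enolate of 16 | CC[Si](CC)(CC)O[C@@H]1CC[C@H]2C=C(O[K])C(=C(C)C)C[C@]2(C)[C@H]1C | intermediate
18 | 9α-hydroxy-3α-triethylsilyloxy-eremophil-7(11)-en-8-one | CC[Si](CC)(CC)O[C@@H]1CC[C@H]2[C@H](O)C(=O)C(=C(C)C)C[C@]2(C)[C@H]1C | intermediate
19 | 9α-(tert-butyldimethylsilyloxy)-3α-triethylsilyloxy-eremophil-7(11)-en-8-one | CC[Si](CC)(CC)O[C@@H]1CC[C@H]2[C@H](O[Si](C)(C)C(C)(C)C)C(=O)C(=C(C)C)C[C@]2(C)[C@H]1C | intermediate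
20 | 9α-(tert-butyldimethylsilyloxy)-3α-hydroxy-eremophil-7(11)-en-8-one | O[C@@H]1CC[C@H]2[C@H](O[Si](C)(C)C(C)(C)C)C(=O)C(=C(C)C)C[C@]2(C)[C@H]1C | intermediate
21 | (S)-pent-1-yn-3-ol | CC[C@H](O)C#C | starting material
22 | lithium (S)-pent-1-yn-3-olate | CC[C@H](O[Li])C#C | intermediate
23 | (S)-trimethyl(pent-1-yn-3-yloxy)silane | CC[C@H](O[Si](C)(C)C)C#C | intermediate
24 | lithium acetylide of 23 | CC[C@H](O[Si](C)(C)C)C#C[Li] | intermediate
25 | tert-butyl (S)-4-(trimethylsilyloxy)hex-2-ynoate | CC[C@H](O[Si](C)(C)C)C#CC(=O)OC(C)(C)C | intermediate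
26 | tert-butyl (S)-4-hydroxyhex-2-ynoate | CC[C@H](O)C#CC(=O)OC(C)(C)C | intermediate
27 | hex-2-ynoic acid | CCCC#CC(=O)O | starting material
28 | tert-butyl (S)-4-(hex-2-ynoyloxy)hex-2-ynoate | CCCC#CC(=O)O[C@H](C#CC(=O)OC(C)(C)C)CC | intermediate
29 | (S)-4-(hex-2-ynoyloxy)hex-2-ynoic acid | CCCC#CC(=O)O[C@H](C#CC(=O)O)CC | intermediate
30 | 3-O-[(S)-4-(hex-2-ynoyloxy)hex-2-ynoyl] ester of 20 | CCCC#CC(=O)O[C@H](C#CC(=O)O[C@@H]1CC[C@H]2[C@H](O[Si](C)(C)C(C)(C)C)C(=O)C(=C(C)C)C[C@]2(C)[C@H]1C)CC | intermediate
31 | 9-O-TBS ether of the target | CCC/C=C\C(=O)O[C@H](/C=C\C(=O)O[C@@H]1CC[C@H]2[C@H](O[Si](C)(C)C(C)(C)C)C(=O)C(=C(C)C)C[C@]2(C)[C@H]1C)CC | intermediate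
32 | CNP0170141.1, (1R,2R,4aR,5S,8aR)-5-hydroxy-1,8a-dimethyl-6-oxo-7-(propan-2-ylidene)decahydronaphthalen-2-yl (S,2Z)-4-[(2Z)-hex-2-enoyloxy]hex-2-enoate | CCC/C=C\C(=O)O[C@H](/C=C\C(=O)O[C@@H]1CC[C@H]2[C@H](O)C(=O)C(=C(C)C)C[C@]2(C)[C@H]1C)CC | target

**Step count and risks**

Total step count: 16. Longest linear sequence: 13 steps (steps 1–10 and 14–16); the side-chain acid takes 3 steps (11–13).

Steps most likely to fail:

1. Step 2 (ring expansion). The methylene carbon C2 may migrate in place of the quaternary C5 in the carbenoid shift. The hindered ketone may be enolised instead of attacked, or the dibromide may undergo β-elimination. Protonation of the enolate may also show poor facial selectivity. The fallback sets out from 2 and comes back at 8, and it replaces the carbenoid by a cationic pinacol-type shift of a diol monosulfonate. Wittig ethylidenation of 2 (Ph3P=CHCH3, THF) should give the (Z)-ethylidene dithiolane F1. MeI/CaCO3 frees the (Z)-ethylidene dienone F2. OsO4/NMO should dihydroxylate only the electron-rich ethylidene, from the α face, to the 3,4-diol F3, and MsCl/pyridine gives the secondary mesylate F4. LiClO4/CaCO3 in THF (or Et2AlCl) then induces the ring expansion, the reaction type of the D-homoannulation of 17-hydroxy-20-sulfonyloxy steroids. Here the quaternary carbon migrates with inversion at C4, which should give the 4α-methyl ene-dione F5. F5 is equilibrated at C4 through its enol (NaOMe, MeOH), 8 is separated and F5 is recycled.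

2. Step 14 (esterification). The activated γ-acyloxy ynoic acid 29 has an acidic propargylic C–H and a carboxylate leaving group at C4, so base may cause loss of configuration or elimination there. The hindered 3α-hydroxyl may also be acylated too slowly. The fallback sets out from 20 and 21 and comes back at 30, and it puts the chain on in two pieces. Silylation of 21 (TESCl, imidazole) gives (S)-triethyl(pent-1-yn-3-yloxy)silane F8. Carboxylation (n-BuLi, then CO2) gives (S)-4-(triethylsilyloxy)hex-2-ynoic acid F9, which has no leaving group at C4. Yamaguchi esterification with 20 gives the 3-O-[(S)-4-(triethylsilyloxy)hex-2-ynoyl] ester F10. PPTS/MeOH removes only the TES group to give the 3-O-[(S)-4-hydroxyhex-2-ynoyl] ester F11. Acylation of F11 with 27 (DCC, DMAP) gives 30.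

3. Step 4 (double reduction). The C8 carbonyl may be over-reduced after early protonation of the enolate. The C3 ketyl may undergo pinacol coupling, or amide base may epimerise C4 before the ketone is reduced. The fallback sets out from 7 and comes back at 10, and it separates the two reductions. The C3 ketone of 7 is reduced with SmI2/H2O/Et3N while the enone is still masked; this single-electron reduction should give the equatorial alcohol, the 3α-hydroxy dithiolane F6. MeI/CaCO3 then frees the 3α-hydroxy enone F7. Li/NH3 with one equivalent of t-BuOH reduces only the enone, the 3-alkoxide being inert, and gives 10.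

**Further compounds**

F1 | step 2 | (Z)-ethylidene dithiolane | C/C=C1/CCC2=CC3(SCCS3)CC[C@]12C
F2 | step 2 | (Z)-ethylidene dienone | C/C=C1/CCC2=CC(=O)CC[C@]12C
F3 | step 2 | 3,4-diol (3α-OH, side-chain carbinol S) | C[C@H](O)[C@@]1(O)CCC2=CC(=O)CC[C@]12C
F4 | step 2 | secondary mesylate of F3 | C[C@H](OS(C)(=O)=O)[C@@]1(O)CCC2=CC(=O)CC[C@]12C
F5 | step 2 | 4α-methyl ene-dione (C4 epimer of 8) | O=C1CCC2=CC(=O)CC[C@]2(C)[C@@H]1C
F6 | step 4 | 3α-hydroxy dithiolane | O[C@@H]1CCC2=CC3(SCCS3)CC[C@]2(C)[C@H]1C
F7 | step 4 | 3α-hydroxy enone | O[C@@H]1CCC2=CC(=O)CC[C@]2(C)[C@H]1C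
F8 | step 14 | (S)-triethyl(pent-1-yn-3-yloxy)silane | CC[C@H](O[Si](CC)(CC)CC)C#C
F9 | step 14 | (S)-4-(triethylsilyloxy)hex-2-ynoic acid | CC[C@H](O[Si](CC)(CC)CC)C#CC(=O)O
F10 | step 14 | 3-O-[(S)-4-(triethylsilyloxy)hex-2-ynoyl] ester of 20 | CC[C@H](O[Si](CC)(CC)CC)C#CC(=O)O[C@@H]1CC[C@H]2[C@H](O[Si](C)(C)C(C)(C)C)C(=O)C(=C(C)C)C[C@]2(C)[C@H]1C
F11 | step 14 | 3-O-[(S)-4-hydroxyhex-2-ynoyl] ester of 20 | CC[C@H](O)C#CC(=O)O[C@@H]1CC[C@H]2[C@H](O[Si](C)(C)C(C)(C)C)C(=O)C(=C(C)C)C[C@]2(C)[C@H]1C
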